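In any closed flask the starting material charged equals what remains, plus product, plus whatever else it has become, and in the east flask it is the limiting reagent, 120 mM against 1500 mM of coupling partner.

| flask | starting material | coupling partner | time |
|---|---|---|---|
| south-east | 250 mM | 500 mM |  |
| north-east | 250 mM | 250 mM |  |
| east | 120 mM | 1500 mM | 11 min |

| run | time / min | [product] / mM |
|---|---|---|
| south-east run | 1.4 | 13.5 |
| south-east run | 2.8 | 40.5 |
| south-east run | 4.1 | 71.6 |
| south-east run | 5.5 | 107.0 |
| south-east run | 6.9 | 140.0 |
| south-east run | 8.2 | 160.4 |
| south-east run | 9.6 | 175.8 |
| south-east run | 11 | 185.3 |
| north-east run | 1.4 | 5.3 |
| north-east run | 2.8 | 10.9 |
| north-east run | 4.1 | 18.9 |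
| north-east run | 5.5 | 29.0 |
| north-east run | 6.9 | 40.5 |
| north-east run | 8.2 | 50.6 |
| north-east run | 9.6 | 63.8 |
| north-east run | 11 | 74.0 |

(scatter of a reading: 0.8 mM)

* the exponent of [coupling partner] in the starting rate at the charge of the south-east run (at the point where two percent of the starting material have become product)
* product in the east run at 11 min, as a share of the starting material charged

- Overall: starting material + coupling partner -> product.
- Constant volume, constant temperature.
- "The second partner" is coupling partner.
- An order is taken over about fifteen percent of the charge, up and down.

The last south-east readings rise by shrinking steps towards a plateau we read, roughly, near 201 mM, so 19.8% of that charge seems not to reach product. Half that plateau stood near 5.5 min, which we take as the mean stay of starting material, and we suppose a steady loss. Missing share over stay gives the share of waiting starting material lost per minute, the leak, 0.0359 /min.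

From below: the first readings of the two runs imply an order of 1.35 in coupling partner, averaged across their charges, so the east flask starts at 0.170 /min; held there against the leak for 11 min, it yields 73.9%.

From above: mid-run, the south-east flask turns 0.186 /min of its remainder, which, scaled with partner and product to the full east charge, gives 0.721 /min and a yield of 95.3%.

A climb between those rates gives a stay of 2.30 min, so we commit to 91.7%.

The forecast gives an order of 1.2 and, for the east run, 98%, a yield above our bracket, holding that “the reaction should be essentially complete”.

The flask gives an order of 1.3 at the south-east charge and 92.5% in the east run, a yield inside the bracket.

    starting material + coupling partner → product (0.03660 /M/min)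
    starting material + 2 coupling partner → product + coupling partner (0.04164 /M²/min)
    starting material → decomposed substrate (0.03426 /min)
    starting material + coupling partner + product → 2 product (4.926 /M²/min)

If we count the missing 7.50% of the east run as lost, our leak, itself a rough reading, puts the mean stay in the east flask near 2.09 min, an estimate. The yield stands there because of the step in which product helps starting material and coupling partner form more product: the simulated east run without that step falls from 92.5% by 24 percentage points. For that run the leak and the unaided rate give 73.9%, and the run stands at 68.7%.

The runs come from a simulation on assumed constants, and the scatter is random.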